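## Structural features

The target is a germacranolide: a ten-membered carbocycle (C1–C10) with two trisubstituted olefins, (Z)-C1=C10 and (E)-C4=C5, on either side of the C2–C3 ethano bridge, fused through C6–C7 to an α-methyl-γ-butyrolactone (O–C6, C7–C11, C12=O). The lactone is cis-fused (H6 and H7 syn) and the four stereocentres are contiguous: C6, C7 and C8 on the carbocycle and the quaternary C11 next to C7, with the C8 oxygen anti to the C7–C11 bond and the C11 oxygen on the convex face of the bicyclic lactone (6S,7R,8S,11S). Two different esters sit on oxygens that are 1,3-related through C7, a secondary acetate at C8 and a tertiary (Z)-2-methylbut-2-enoate (angelate) at C11, so acyl migration and Z→E isomerisation to the tiglate are real risks. The cyclodeca-1,5-diene is the fragile core: it is open to acid-induced transannular cyclisation and to Cope rearrangement, and the lactone can translactonise to O8 once that hydroxyl is free. The real difficulty is the medium ring itself, with one Z and one E trisubstituted olefin, next to three contiguous stereocentres that are hard to control on a flexible ring. The key step exploits the fact that C10=C1 and C4=C5 are separated by exactly two sp3 carbons: the ring is the 2,3-dihydro form of the cyclodeca-1,3,5-triene released when a ring-A cyclohexa-1,3-diene (C1=C2–C3=C4), fused to ring B through C5–C10, opens electrocyclically. All four stereocentres lie on ring B and the lactone, outside the reacting hexatriene, so they can be set on a rigid cis-decalin and carried through the opening untouched.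

## Logic of the disconnections

29 ⇒ 28. The C2–C3 single bond is taken back to a cis olefin (two C–H bonds removed). This turns the skipped diene into the conjugated triene that an electrocyclic reaction can deliver. Nothing is gained in size, but the target becomes linked to a bicyclic precursor. The forward reduction must pick the one disubstituted olefin of 28 out of four C=C bonds and must run cold, because 28 recloses on warming.

28 ⇒ 27. The triene is closed across C5–C10, the bond that the forward step breaks; the forward step forms no σ bond. The medium ring and both trisubstituted olefin geometries are exchanged for a cis-decalin with two sacrificial stereocentres, C5 and C10. The forward opening must turn C9 and H5 inward and C6 and C14 outward. For this, 27 needs the cis ring fusion with H5 and C14 on the face of O6 and C11, and light that the ester chromophore does not absorb.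

27 ⇒ 22 + 23. The two ester C–O bonds (O8–acetyl, O11–angeloyl) are cut. Both esters are base-labile and the angelate isomerises, so they are attached after the last enolate step but before the ring is opened, while the skeleton is still the robust decalin. The gain is 22, with a single silyl ether. The tertiary O11 must be acylated first, while O8 is still silylated (25), so that no second ester can migrate. The silyl ether must then come off without forming an alkoxide (26).

22 ⇒ 21. The C11–O bond is cut to the lactone enolate. On the cis-fused bicycle the convex face is open, so the oxygen arrives with the required sense. The C11 stereocentre is removed and any C11 epimer mixture serves. The forward step requires that 21 has no other enolisable site, which is why it comes after the ring-A ketone is gone, and an oxidant that spares the diene.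

21 ⇒ 18 (through 20 and 19). The C1=C2 and C3=C4 π bonds are exchanged for a C3 carbonyl. A ketone lets both olefins be placed regiospecifically: C1=C2 by dehydrogenation of the kinetic enolate, C3=C4 by reduction of the enol triflate. The forward steps need enolisation of 18 toward C2 and of 19 toward C4, with the lactone α-proton left alone.

18 ⇒ 15 (through 17 and 16). The lactone acyl bond C12–O6 is cut, C12 and C3 are taken to the alcohol level, and the C4–H and C5–H bonds are removed. The 6β-hydroxyl can both accept the side chain as a cis-lactone and steer hydrogen to the β face. This returns to an enone with an intact isopropenyl group. The forward steps need a hydroboration selective for the 1,1-disubstituted olefin, hydrogen delivered cis to O3 and O6, and an oxidation that closes only the five-membered lactone.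

15 ⇒ 13. The C6–O bond is cut. C6 is the γ-carbon of the enone and is reached through the extended dienol ether. The forward oxidation must attack C6 from the β (axial) face.

13 ⇒ 8 + 9. Ring A is cut at C4=C5 (aldol condensation) and C1–C10 (conjugate addition). This gives a monocyclic ketone and a five-carbon enone. The new chain must enter trans to the C7 substituent, against the substrate's own preference, which calls for a chiral-imine version of the addition.

8 ⇒ 4 (through 7, 6 and 5). The carbonyl is moved back across the enone (1,3-transposition; C–O bonds exchanged between the two termini). The silyloxy carbon was made at an easily oxidised α′ position and must end up γ to the carbonyl, a position that cannot be oxygenated directly with confidence. The forward sequence must leave the silyl ether and the C5 stereocentre untouched.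

4 ⇒ 1. The O–Si and C6–O bonds are cut. The kinetic enolate of 1 is oxidised anti to the isopropenyl group, which fixes the future C8 configuration from the single stereocentre of 1.

## Other disconnections considered

Alternative 1: The cut removes C7–C8 and O–C6 and unfolds the carbocycle to the open-chain nitro triene A1. Its olefin geometries (Z at C1=C10, E at C4=C5, E at C6=C7) come from acyclic building blocks and its only stereocentre is the quaternary C11. Forward, dehydration of the primary nitro group (PhNCO, Et3N) gives the nitrile oxide at C8. This must add across C6=C7 with its carbon on C7, closing the ten-membered ring and the bridging isoxazoline A2 in one step.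
- In favour: the ring, the C6–O bond and a masked C8 carbonyl arise together. Syn addition to the E olefin translates directly into the syn H6/H7 relationship of the cis-lactone. The allylic C11 silyloxy group can steer the dipole to one olefin face.
- Better than the chosen plan: both trisubstituted olefin geometries are built in from the start and do not depend on a torquoselective event.
- Against: a ten-membered closure is entropically and enthalpically costly, and furoxan formation competes unless dilution is high. Bonding of the dipole carbon to C6 would give a nine-membered ring instead. Face selectivity rests on one acyclic stereocentre. Afterwards the N–O bond and then the C8 ketone must be reduced selectively on the flexible, acid-sensitive cyclodecadiene.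
- Comparison: the alternative should be clearly shorter and needs neither light nor a thermally labile triene. The chosen plan gets the ring from a unimolecular bond cleavage of a preformed bicycle and sets C6, C7 and C8 on a chair cyclohexane. Its key step is stereospecific by orbital symmetry, whereas the cycloaddition is stereospecific only with respect to the olefin, not the face.

Alternative 2: The cut is the C6–C7 bond. Retrosynthetically the O–C13 ether bond is re-formed, leading to the thirteen-membered cyclic diallyl ether A3, drawn with C8 and C13 trans across the C7=C11 ring olefin. Forward, n-BuLi removes a proton at C6 of A3 and the α-oxy allyl anion undergoes a [2,3]-Wittig shift onto C7. This forms C6–C7, breaks O–C13 and contracts the ether ring to the cyclodecadienol A4, creating the C6 carbinol, the C7 stereocentre and the C11=C13 methylene together.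
- In favour: a thirteen-membered ether should close far more readily than a ten-membered carbocycle. The rearrangement is a low-temperature, irreversible, concerted anionic step, and the olefin geometries again come from acyclic precursors.
- Equal or better than the chosen plan: the product is the skipped diene itself, so no labile triene and no selective reduction are needed; operationally this is the more robust.
- Against: two allylic ether carbons (C6 and C13) can be deprotonated, each opening a different [2,3] or [1,2] pathway. The syn relationship of O6 and C11 must come from the folding of a flexible transannular transition state, relayed only from the C8 silyloxy centre. C11 stays sp2, so the C12 oxidation, the lactonisation and the tertiary C11–O centre all remain to be made on the sensitive germacradiene.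
- Comparison: step count similar or slightly lower and olefin geometry secure, but the C6/C7 pair is less predictable. The chosen plan fixes that pair on ring B of a decalin by a face-selective γ-oxidation and by keeping the chiral-pool C7 centre.

Alternative 3: The cut re-forms C5–C10 and breaks C2–C3. The ten-membered ring folds back to ring B as the cis-1,2-dialkenylcyclohexanol A5. In A5 an isopropenyl group sits on the C5 carbinol carbon and a vinyl group on the quaternary C10, cis to each other. Forward, the C5 potassium alkoxide of A5 (KH, 18-crown-6) undergoes the anionic oxy-Cope rearrangement, forming C2–C3 and cleaving C5–C10. The resulting C4=C5 enolate is trapped with PhNTf2 as the enol triflate A6, whose later reduction gives the C4=C5 olefin.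
- Equal to the chosen plan on structure: it uses a six-membered ring B as the template for C6, C7 and C8 and breaks the same C5–C10 bond.
- Better in mechanism and product handling: the [3,3] shift is a ground-state reaction with a large anionic driving force. It delivers C2–C3 directly as a single bond, with no triene, no diimide step and no stationary mixture. The chair-like transition state of a cis-dialkenyl ring is expected to give one Z and one E olefin.
- Against: the substrate A5 needs two adjacent fully substituted carbons with the alkenyl groups cis and correctly related to C6–C8. That means adding an isopropenyl metal to a very hindered α-quaternary, α′-alkoxy ketone with facial control. Which olefin becomes Z depends on which alkenyl group is axial in the reacting chair. Three protecting groups and the triflate must then be removed or exchanged, and C12 oxidised and lactonised, on the acid- and heat-sensitive germacradiene; the chosen plan finishes all of this on the decalin.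
- Note: the carbon skeleton of A6 has the target's C4=C5 geometry, although the triflate oxygen makes the formal descriptor Z.
- Comparison: step economy is comparable; a safer key step is traded for a harder substrate synthesis and a heavier end game.

Key step: step 20

Remarks on the chemistry
- The electrocyclic step closes no ring: it cleaves C5–C10, so the ring count falls by one and no skeletal bond or stereocentre is made. The dienolide and trienolide skeletons (27 and 28) map onto the target at C6, C7, C8 and C11 without change.
- Improved precursor: 27 already carries the C11 angelate as a spectator group. Acylating a tertiary alcohol on the finished germacradiene, next to the C8 acetate, would risk acetyl migration, tiglate formation and transannular reactions. Skeleton and disconnection are unchanged.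
- The C8 oxygen is not introduced at the γ-carbon (C4) of (R)-carvone. Carvone is deprotonated kinetically at C6 and its extended dienol forms are one tautomerisation from carvacrol, so no dependable γ-oxygenation follows. The oxygen is put on the α′-carbon of (S)-carvone and the enone is then transposed, which gives the same ring-B configuration.
- Plain base-mediated annulation of a 5-isopropenyl-2-methylcyclohexanone is expected to place the new chain cis to the isopropenyl group. That gives the C10 epimer, whose cis-fused diene would open to the 1(10)E,4Z isomer, so the chiral-imine variant is used.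
- Assumption: C2 of 8 and 10 and C11 of 16–21 are carried as epimer mixtures (erased or converged later) and are left undefined in the SMILES. C4 of 17–19 is drawn as formed by cis-addition of hydrogen and is erased in step 14.

## Route

Step 1
Reactants: 1 (S)-carvone
Product: 3 trans-6-hydroxycarvone [(5R,6R)-6-hydroxy-2-methyl-5-(prop-1-en-2-yl)cyclohex-2-en-1-one], via trimethylsilyl dienol ether 2 (not isolated)
Conditions: LiN(i-Pr)2, THF, −78 °C; Me3SiCl; then mCPBA, NaHCO3, CH2Cl2, −20 °C; 1 M HCl, THF, 0 °C
Reagents that add atoms: 3-chloroperoxybenzoic acid (mCPBA), O=C(OO)c1cccc(Cl)c1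
Why: Rubottom oxidation: kinetic deprotonation of the enone occurs at C6 (α′), and the peracid attacks the cross-conjugated silyl dienol ether at C6 anti to the neighbouring isopropenyl group, so the new hydroxyl (the future C8 oxygen) is trans to it; the enol ether reacts far faster than the isopropenyl olefin.

Step 2
Reactants: 3 trans-6-hydroxycarvone
Product: 4 (5R,6R)-6-(tert-butyldimethylsilyloxy)-2-methyl-5-(prop-1-en-2-yl)cyclohex-2-en-1-one
Conditions: t-BuMe2SiCl, imidazole, DMF, rt
Reagents that add atoms: tert-butyldimethylsilyl chloride, CC(C)(C)[Si](C)(C)Cl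
Why: Standard silyl ether formation; the silyl ether withstands the peroxide, hydrazine, hydride, alkoxide, borane and amide-base steps that follow and is removed only in step 18.

Step 3
Reactants: 4 (5R,6R)-6-(tert-butyldimethylsilyloxy)-2-methyl-5-(prop-1-en-2-yl)cyclohex-2-en-1-one
Product: 5 2,3-epoxide of 4 (oxirane oxygen anti to the isopropenyl group)
Conditions: 30% H2O2, NaOH (cat.), MeOH, 0 °C
Reagents that add atoms: hydrogen peroxide, OO
Why: Weitz–Scheffer epoxidation: hydroperoxide adds to the enone β-carbon and closes onto C2, leaving the isolated isopropenyl olefin alone; the epoxide configuration is immaterial because both epoxide carbons become sp2 within two steps.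

Step 4
Reactants: 5 2,3-epoxide of 4
Product: 6 (4S,5R)-4-(tert-butyldimethylsilyloxy)-2-methyl-5-(prop-1-en-2-yl)cyclohex-2-en-1-ol (carbinol cis to the silyloxy group)
Conditions: N2H4·H2O, AcOH (cat.), MeOH, 0 °C → rt
Reagents that add atoms: none
Why: Wharton transposition: the epoxy hydrazone opens to an alkenyl diazene that loses N2, so the former carbonyl carbon becomes vinylic CH and the oxygen appears on the former β-carbon; the silyloxy carbon thereby becomes γ to the future carbonyl.

Step 5
Reactants: 6 (4S,5R)-4-(tert-butyldimethylsilyloxy)-2-methyl-5-(prop-1-en-2-yl)cyclohex-2-en-1-ol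
Product: 7 (4S,5R)-4-(tert-butyldimethylsilyloxy)-2-methyl-5-(prop-1-en-2-yl)cyclohex-2-en-1-one
Conditions: MnO2 (excess), CH2Cl2, rt
Reagents that add atoms: none
Why: Selective oxidation of the allylic alcohol to the enone; 7 is a 4-silyloxycarvone whose C5 has the configuration of (R)-carvone, with the C4 oxygen trans to the isopropenyl group.

Step 6
Reactants: 7 (4S,5R)-4-(tert-butyldimethylsilyloxy)-2-methyl-5-(prop-1-en-2-yl)cyclohex-2-en-1-one
Product: 8 (4S,5R)-4-(tert-butyldimethylsilyloxy)-2-methyl-5-(prop-1-en-2-yl)cyclohexan-1-one (C2 epimers)
Conditions: LiBH(s-Bu)3, THF, −78 °C; aq. NH4Cl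
Reagents that add atoms: none
Why: Conjugate reduction of a β-unsubstituted cyclohexenone by a hindered borohydride, as for carvone itself; the isopropenyl group is untouched and the C2 configuration is irrelevant because C2 becomes quaternary in step 7.

Step 7
Reactants: 8 (4S,5R)-4-(tert-butyldimethylsilyloxy)-2-methyl-5-(prop-1-en-2-yl)cyclohexan-1-one, 9 ethyl vinyl ketone
Product: 12 (2R,4S,5R)-4-(tert-butyldimethylsilyloxy)-2-methyl-2-(3-oxopentyl)-5-(prop-1-en-2-yl)cyclohexan-1-one, via ketimine 10 (not isolated), via Michael-adduct ketimine 11 (not isolated)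
Conditions: (R)-PhCH(CH3)NH2, TsOH (cat.), toluene, reflux (−H2O); 9, THF, 40 °C; 10% aq. AcOH, rt
Reagents that add atoms: water, O
Why: Chiral-imine Michael reaction: the more substituted secondary enamine tautomer adds to the enone through a compact aza-ene-like transition state on the face left open by the auxiliary, so the chain enters trans to the isopropenyl group and the methyl (future C14) ends cis to it; the (R)-amine is the enantiomer that overrides the substrate's preference for attack cis to isopropenyl in the parent dihydrocarvone series. Dilute aqueous acid then hydrolyses the imine, returning the ring carbonyl and releasing the auxiliary.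

Step 8
Reactants: 12 (2R,4S,5R)-4-(tert-butyldimethylsilyloxy)-2-methyl-2-(3-oxopentyl)-5-(prop-1-en-2-yl)cyclohexan-1-one
Product: 13 8α-(tert-butyldimethylsilyloxy)eudesma-4,11-dien-3-one (7αH; 10β-methyl)
Conditions: NaOMe, MeOH, rt → 45 °C
Reagents that add atoms: none
Why: Intramolecular aldol condensation and dehydration complete the Robinson annulation; only the ethyl ketone methylene can close a six-membered ring onto the ring carbonyl, giving the 4-methyl enone.

Step 9
Reactants: 13 8α-(tert-butyldimethylsilyloxy)eudesma-4,11-dien-3-one
Product: 15 6β-hydroxy-8α-(tert-butyldimethylsilyloxy)eudesma-4,11-dien-3-one, via 3-silyloxy-3,5-diene 14 (not isolated)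
Conditions: Me3SiOTf, Et3N, CH2Cl2, 0 °C; then mCPBA, NaHCO3, CH2Cl2, −20 °C; 1 M HCl, THF, 0 °C
Reagents that add atoms: 3-chloroperoxybenzoic acid (mCPBA), O=C(OO)c1cccc(Cl)c1
Why: Vinylogous Rubottom oxidation: the ring-fused enone gives the extended (heteroannular) dienol ether, which the peracid attacks at the γ-carbon C6 from the axial β face, as in 3,5-dienol ethers of 10-methyl-4-en-3-ones; this sets C6–O cis to the C7 side chain, and the electron-rich diene reacts before the isopropenyl olefin.

Step 10
Reactants: 15 6β-hydroxy-8α-(tert-butyldimethylsilyloxy)eudesma-4,11-dien-3-one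
Product: 16 8α-(tert-butyldimethylsilyloxy)eudesm-4-ene-3β,6β,12-triol (C11 epimers)
Conditions: 9-BBN (3.5 equiv), THF, 0 °C → rt; NaOH, 30% H2O2, 0 °C
Reagents that add atoms: hydrogen peroxide, OO
Why: 9-BBN hydroborates the 1,1-disubstituted olefin at its terminal carbon and reduces the enone carbonyl 1,2, while the tetrasubstituted C4=C5 is inert to it; hydride reaches C3 from the α face, away from the C10 methyl, so both ring carbinols are β, and the C11 configuration is irrelevant until step 16.

Step 11
Reactants: 16 8α-(tert-butyldimethylsilyloxy)eudesm-4-ene-3β,6β,12-triol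
Product: 17 8α-(tert-butyldimethylsilyloxy)-4βH,5βH-eudesmane-3β,6β,12-triol (cis-decalin; C11 epimers)
Conditions: H2 (1–3 atm), [Ir(cod)(PCy3)(py)]PF6 (10–15 mol%), CH2Cl2, rt
Reagents that add atoms: none
Why: Hydroxyl-directed homogeneous hydrogenation: the two allylic hydroxyls at C3 and C6 both lie on the β face and bind the cationic iridium, which then delivers H2 to that face of the tetrasubstituted olefin; H5 ends cis to the C10 methyl (cis ring fusion) and no allylic C–O bond is hydrogenolysed.

Step 12
Reactants: 17 8α-(tert-butyldimethylsilyloxy)-4βH,5βH-eudesmane-3β,6β,12-triol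
Product: 18 8α-(tert-butyldimethylsilyloxy)-3-oxo-4βH,5βH-eudesman-12,6β-olide (C11 epimers)
Conditions: PhI(OAc)2 (3.5 equiv), TEMPO (0.2 equiv), CH2Cl2, rt
Reagents that add atoms: none
Why: Oxoammonium oxidation takes the primary alcohol to the aldehyde, which closes to the five-membered lactol with the syn 6β-hydroxyl and is oxidised on to the cis-fused lactone; the C3 carbinol goes to the ketone under the same conditions.

Step 13
Reactants: 18 8α-(tert-butyldimethylsilyloxy)-3-oxo-4βH,5βH-eudesman-12,6β-olide
Product: 19 8α-(tert-butyldimethylsilyloxy)-3-oxo-4βH,5βH-eudesm-1-en-12,6β-olide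
Conditions: LiN(i-Pr)2 (1.05 equiv), THF, −78 °C; PhS(Cl)=N-t-Bu, −78 °C
Reagents that add atoms: none
Why: Mukaiyama dehydrogenation: the amide base removes the less hindered C2 proton of the ketone, which is more acidic than the lactone α-proton, and the sulfinimidoyl chloride gives an α-sulfilimine that undergoes syn-elimination to the 1-en-3-one; C5 is not touched.

Step 14
Reactants: 19 8α-(tert-butyldimethylsilyloxy)-3-oxo-4βH,5βH-eudesm-1-en-12,6β-olide
Product: 20 8α-(tert-butyldimethylsilyloxy)-3-(trifluoromethanesulfonyloxy)-5βH-eudesma-1,3-dien-12,6β-olide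
Conditions: KN(SiMe3)2 (1.1 equiv), THF, −78 °C; PhNTf2; aq. NH4Cl
Reagents that add atoms: N-phenylbis(trifluoromethanesulfonimide), O=S(=O)(N(c1ccccc1)S(=O)(=O)C(F)(F)F)C(F)(F)F
Why: Enol triflate formation: C4 is the only enolisable position of the enone because C10 is quaternary, and O-sulfonylation of its cross-conjugated dienolate fixes both ring-A double bonds (C1=C2, C3=C4) in place.

Step 15
Reactants: 20 8α-(tert-butyldimethylsilyloxy)-3-(trifluoromethanesulfonyloxy)-5βH-eudesma-1,3-dien-12,6β-olide
Product: 21 8α-(tert-butyldimethylsilyloxy)-5βH-eudesma-1,3-dien-12,6β-olide (C11 epimers)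
Conditions: Pd(OAc)2 (5 mol%), PPh3, Bu3N, HCO2H, DMF, 60 °C
Reagents that add atoms: none
Why: Palladium-catalysed formate reduction of a dienyl triflate: oxidative addition to zerovalent palladium formed in situ, exchange for formate, loss of CO2 and C–H reductive elimination replace the triflate by hydrogen without moving the diene.

Step 16
Reactants: 21 8α-(tert-butyldimethylsilyloxy)-5βH-eudesma-1,3-dien-12,6β-olide
Product: 22 (11S)-11-hydroxy-8α-(tert-butyldimethylsilyloxy)-5βH-eudesma-1,3-dien-12,6β-olide
Conditions: KN(SiMe3)2, THF, −78 °C; 3-phenyl-2-(phenylsulfonyl)oxaziridine, −78 °C; aq. NH4Cl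
Reagents that add atoms: 3-phenyl-2-(phenylsulfonyl)oxaziridine, O=S(=O)(N1OC1c1ccccc1)c1ccccc1
Why: Davis oxidation of the lactone enolate, the only enolisable site left: the oxaziridine reaches C11 on the convex face of the cis-fused bicycle, anti to C8, which gives the 11S carbinol and converges both C11 epimers; the reagent does not epoxidise the diene at −78 °C.

Step 17
Reactants: 22 (11S)-11-hydroxy-8α-(tert-butyldimethylsilyloxy)-5βH-eudesma-1,3-dien-12,6β-olide, 23 angelic acid
Product: 25 (11S)-11-angeloyloxy-8α-(tert-butyldimethylsilyloxy)-5βH-eudesma-1,3-dien-12,6β-olide, via mixed anhydride 24 (not isolated)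
Conditions: 23, 2,4,6-Cl3C6H2COCl, Et3N, toluene, rt; 22, LiN(SiMe3)2 (1.05 equiv), THF, −78 °C; then 24, −78 → 0 °C; aq. NH4Cl
Reagents that add atoms: none
Why: Yamaguchi-type esterification: the lithium alkoxide of the tertiary alcohol attacks the unhindered angeloyl carbonyl of the mixed anhydride at low temperature without a nucleophilic catalyst, so the Z olefin is not scrambled; no other ester is present at this stage, so no acyl group can migrate.

Step 18
Reactants: 25 (11S)-11-angeloyloxy-8α-(tert-butyldimethylsilyloxy)-5βH-eudesma-1,3-dien-12,6β-olide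
Product: 26 (11S)-11-angeloyloxy-8α-hydroxy-5βH-eudesma-1,3-dien-12,6β-olide
Conditions: HF·pyridine, pyridine, THF, 0 °C → rt
Reagents that add atoms: none
Why: Fluoride cleavage of the silyl ether under buffered acidic conditions; no alkoxide is formed, so the C11 ester does not migrate to O8 and the lactone does not translactonise.

Step 19
Reactants: 26 (11S)-11-angeloyloxy-8α-hydroxy-5βH-eudesma-1,3-dien-12,6β-olide
Product: 27 (11S)-8α-acetoxy-11-angeloyloxy-5βH-eudesma-1,3-dien-12,6β-olide (cis-fused; precursor of the key step)
Conditions: Ac2O, pyridine, DMAP (cat.), CH2Cl2, 0 °C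
Reagents that add atoms: acetic anhydride, CC(=O)OC(C)=O
Why: Acylation of the only free, secondary hydroxyl under mild conditions that do not isomerise an existing angelate ester.

Step 20
Reactants: 27 (11S)-8α-acetoxy-11-angeloyloxy-5βH-eudesma-1,3-dien-12,6β-olide
Product: 28 (1(10)Z,2Z,4E,11S)-8α-acetoxy-11-angeloyloxygermacra-1(10),2,4-trien-12,6β-olide (kept in solution at −78 °C)
Conditions: hν (300 nm), degassed THF (0.005 M), −78 °C
Reagents that add atoms: none
Why: Excitation of the ring-A diene (λmax near 268 nm, irradiated on its long-wavelength edge) leads from the excited singlet to a conrotatory six-electron electrocyclic opening that cleaves the C5–C10 σ bond and leaves the C10=C1, C2=C3 and C4=C5 π bonds; no σ bond is formed. The closest known reaction type is the photochemical opening of ring-fused cyclohexa-1,3-dienes to cyclodeca-1,3,5-trienes, the reaction that turns provitamin D into previtamin D. No ring is closed: the ring-fusion bond is broken, the bicyclo[4.4.0]decadiene becomes the ten-membered triene, and no closure mode applies. No stereocentre is created; C5 and C10 are erased, while C6, C7, C8 and C11 lie outside the hexatriene and are untouched. The step needs one of the two conrotatory senses, the one that turns C9 and H5 inward and C6 and C14 outward (1(10)Z,4E) and not the reverse (1(10)E,4Z). The sense follows the ground-state helicity of the diene: with the cis fusion of 27, the ring-B chair that keeps C11 and the C8 acetate equatorial makes C9 pseudoaxial and C6 pseudoequatorial on ring A, and pseudoaxial groups rotate inward. At −78 °C this conformer should dominate and the triene cannot reclose thermally, while 300 nm light is absorbed by the diene, hardly by the twisted triene and not by the angelate. The mixture is taken to its stationary composition, 28 is used cold in step 21 and unchanged 27 is recovered for another pass.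

Step 21
Reactants: 28 (1(10)Z,2Z,4E,11S)-8α-acetoxy-11-angeloyloxygermacra-1(10),2,4-trien-12,6β-olide
Product: 29 target, (1(10)Z,4E,6S,7R,8S,11S)-8-acetoxy-11-angeloyloxygermacra-1(10),4-dien-12,6-olide
Conditions: KO2C–N=N–CO2K (excess), AcOH, MeOH–THF, −78 → −20 °C
Reagents that add atoms: none
Why: Diimide reduction: diimide formed from the azodicarboxylate and acetic acid transfers two hydrogens suprafacially through a six-membered transition state to the strained, unhindered cis-disubstituted C2=C3 bond, while the trisubstituted C1=C10, C4=C5 and angelate olefins react far more slowly; the low temperature keeps 28 from disrotatory reclosure before it is reduced.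

## Compound list

1 | (S)-carvone | CC(=C)[C@H]1CC=C(C)C(=O)C1 | starting material
2 | cross-conjugated trimethylsilyl dienol ether of 1 | CC(=C)[C@H]1CC=C(C)C(O[Si](C)(C)C)=C1 | intermediate
3 | trans-6-hydroxycarvone, (5R,6R)-6-hydroxy-2-methyl-5-(prop-1-en-2-yl)cyclohex-2-en-1-one | CC(=C)[C@H]1CC=C(C)C(=O)[C@@H]1O | intermediate
4 | (5R,6R)-6-(tert-butyldimethylsilyloxy)-2-methyl-5-(prop-1-en-2-yl)cyclohex-2-en-1-one | CC(=C)[C@H]1CC=C(C)C(=O)[C@@H]1O[Si](C)(C)C(C)(C)C | intermediate
5 | 2,3-epoxide of 4, oxirane oxygen anti to the isopropenyl group | CC(=C)[C@H]1C[C@@H]2O[C@]2(C)C(=O)[C@@H]1O[Si](C)(C)C(C)(C)C | intermediate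
6 | (4S,5R)-4-(tert-butyldimethylsilyloxy)-2-methyl-5-(prop-1-en-2-yl)cyclohex-2-en-1-ol, carbinol cis to the silyloxy group | CC(=C)[C@H]1C[C@H](O)C(C)=C[C@@H]1O[Si](C)(C)C(C)(C)C | intermediate
7 | (4S,5R)-4-(tert-butyldimethylsilyloxy)-2-methyl-5-(prop-1-en-2-yl)cyclohex-2-en-1-one | CC(=C)[C@@H]1[C@@H](O[Si](C)(C)C(C)(C)C)C=C(C)C(=O)C1 | intermediate
8 | (4S,5R)-4-(tert-butyldimethylsilyloxy)-2-methyl-5-(prop-1-en-2-yl)cyclohexan-1-one, C2 epimers | CC(=C)[C@@H]1[C@@H](O[Si](C)(C)C(C)(C)C)CC(C)C(=O)C1 | intermediate
9 | ethyl vinyl ketone (pent-1-en-3-one) | CCC(=O)C=C | starting material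
10 | ketimine of 8 with (R)-1-phenylethylamine | CC(=C)[C@@H]1[C@@H](O[Si](C)(C)C(C)(C)C)CC(C)C(=N[C@H](C)c2ccccc2)C1 | intermediate
11 | Michael-adduct ketimine (C2 quaternary, 3-oxopentyl chain trans to isopropenyl) | CC(=C)[C@@H]1[C@@H](O[Si](C)(C)C(C)(C)C)C[C@@](C)(CCC(=O)CC)C(=N[C@H](C)c2ccccc2)C1 | intermediate
12 | (2R,4S,5R)-4-(tert-butyldimethylsilyloxy)-2-methyl-2-(3-oxopentyl)-5-(prop-1-en-2-yl)cyclohexan-1-one | CC(=C)[C@@H]1[C@@H](O[Si](C)(C)C(C)(C)C)C[C@@](C)(CCC(=O)CC)C(=O)C1 | intermediate
13 | 8α-(tert-butyldimethylsilyloxy)eudesma-4,11-dien-3-one (7αH, 10β-methyl) | CC(=C)[C@@H]1[C@@H](O[Si](C)(C)C(C)(C)C)C[C@@]2(C)CCC(=O)C(C)=C2C1 | intermediate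
14 | 3-(trimethylsilyloxy)-8α-(tert-butyldimethylsilyloxy)eudesma-3,5,11-triene | CC(=C)[C@@H]1[C@@H](O[Si](C)(C)C(C)(C)C)C[C@@]2(C)CCC(O[Si](C)(C)C)=C(C)C2=C1 | intermediate
15 | 6β-hydroxy-8α-(tert-butyldimethylsilyloxy)eudesma-4,11-dien-3-one | CC(=C)[C@@H]1[C@@H](O[Si](C)(C)C(C)(C)C)C[C@@]2(C)CCC(=O)C(C)=C2[C@@H]1O | intermediate
16 | 8α-(tert-butyldimethylsilyloxy)eudesm-4-ene-3β,6β,12-triol, C11 epimers | OCC(C)[C@@H]1[C@@H](O[Si](C)(C)C(C)(C)C)C[C@@]2(C)CC[C@H](O)C(C)=C2[C@@H]1O | intermediate
17 | 8α-(tert-butyldimethylsilyloxy)-4βH,5βH-eudesmane-3β,6β,12-triol, cis-decalin, C11 epimers | OCC(C)[C@@H]1[C@@H](O[Si](C)(C)C(C)(C)C)C[C@@]2(C)CC[C@H](O)[C@@H](C)[C@H]2[C@@H]1O | intermediate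
18 | 8α-(tert-butyldimethylsilyloxy)-3-oxo-4βH,5βH-eudesman-12,6β-olide, C11 epimers | CC1C(=O)O[C@H]2[C@@H]3[C@H](C)C(=O)CC[C@]3(C)C[C@H](O[Si](C)(C)C(C)(C)C)[C@H]21 | intermediate
19 | 8α-(tert-butyldimethylsilyloxy)-3-oxo-4βH,5βH-eudesm-1-en-12,6β-olide, C11 epimers | CC1C(=O)O[C@H]2[C@@H]3[C@H](C)C(=O)C=C[C@]3(C)C[C@H](O[Si](C)(C)C(C)(C)C)[C@H]21 | intermediate
20 | 8α-(tert-butyldimethylsilyloxy)-3-(trifluoromethanesulfonyloxy)-5βH-eudesma-1,3-dien-12,6β-olide, C11 epimers | CC1C(=O)O[C@H]2[C@@H]3C(C)=C(OS(=O)(=O)C(F)(F)F)C=C[C@]3(C)C[C@H](O[Si](C)(C)C(C)(C)C)[C@H]21 | intermediate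
21 | 8α-(tert-butyldimethylsilyloxy)-5βH-eudesma-1,3-dien-12,6β-olide, C11 epimers | CC1C(=O)O[C@H]2[C@@H]3C(C)=CC=C[C@]3(C)C[C@H](O[Si](C)(C)C(C)(C)C)[C@H]21 | intermediate
22 | (11S)-11-hydroxy-8α-(tert-butyldimethylsilyloxy)-5βH-eudesma-1,3-dien-12,6β-olide | O[C@]1(C)C(=O)O[C@H]2[C@@H]3C(C)=CC=C[C@]3(C)C[C@H](O[Si](C)(C)C(C)(C)C)[C@H]21 | intermediate
23 | angelic acid, (Z)-2-methylbut-2-enoic acid | C/C=C(/C)C(=O)O | starting material
24 | angelic 2,4,6-trichlorobenzoic anhydride | C/C=C(/C)C(=O)OC(=O)c1c(Cl)cc(Cl)cc1Cl | intermediate
25 | (11S)-11-angeloyloxy-8α-(tert-butyldimethylsilyloxy)-5βH-eudesma-1,3-dien-12,6β-olide | C/C=C(/C)C(=O)O[C@]1(C)C(=O)O[C@H]2[C@@H]3C(C)=CC=C[C@]3(C)C[C@H](O[Si](C)(C)C(C)(C)C)[C@H]21 | intermediate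
26 | (11S)-11-angeloyloxy-8α-hydroxy-5βH-eudesma-1,3-dien-12,6β-olide | C/C=C(/C)C(=O)O[C@]1(C)C(=O)O[C@H]2[C@@H]3C(C)=CC=C[C@]3(C)C[C@H](O)[C@H]21 | intermediate
27 | (11S)-8α-acetoxy-11-angeloyloxy-5βH-eudesma-1,3-dien-12,6β-olide, cis-fused | C/C=C(/C)C(=O)O[C@]1(C)C(=O)O[C@H]2[C@@H]3C(C)=CC=C[C@]3(C)C[C@H](OC(C)=O)[C@H]21 | intermediate
28 | (1(10)Z,2Z,4E,11S)-8α-acetoxy-11-angeloyloxygermacra-1(10),2,4-trien-12,6β-olide | C/C=C(/C)C(=O)O[C@]1(C)C(=O)O[C@H]2/C=C(\C)/C=C\C=C(\C)C[C@H](OC(C)=O)[C@H]21 | intermediate
29 | (1(10)Z,4E,6S,7R,8S,11S)-8-acetoxy-11-angeloyloxygermacra-1(10),4-dien-12,6-olide | C/C=C(/C)C(=O)O[C@]1(C)C(=O)O[C@H]2/C=C(\C)CC/C=C(/C)C[C@H](OC(C)=O)[C@H]21 | target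

## Step count and least certain steps

Total step count: 21. Longest linear sequence: 21 steps, from 1 to 29; 9 and 23 enter at steps 7 and 17.

Step 20 (key step). Most likely to go wrong:
- conversion stalling, because diene and triene interconvert under light and settle at a stationary mixture;
- partial opening through the minor ring-B chair, which turns the termini the other way and gives the 1(10)E,4Z isomer;
- thermal reclosure of 28 if the solution warms;
- Z→E isomerisation of the angelate if shorter wavelengths reach it.

Fallback (postpone the angelate so the opening substrate has a single chromophore): from 22, HF·pyridine should give the (11S)-8α,11-dihydroxy dienolide F1. Ac2O–pyridine at 0 °C should acetylate only the secondary hydroxyl, giving the 8α-acetoxy-11-hydroxy dienolide F2. Irradiation as in step 20 should then give the 11-hydroxy trienolide F3, and diimide as in step 21 the 11-hydroxy germacradienolide F4. Esterification of the tertiary alcohol of F4 with mixed anhydride 24 (Et3N, toluene, 60 °C, no nucleophilic catalyst) returns to the route at 29. The price is an acylation on the labile germacradiene.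

Step 7. Most likely to go wrong: loss of facial control in the Michael addition. The substrate prefers axial attack cis to the isopropenyl group, and the extra silyloxy group makes the conformer needed for attack on the other face less accessible, so the C10 epimer may intrude.

Fallback (ring A by cycloaddition, known to occur anti to the isopropenyl group of carvone): the fallback sets out from 4 and 9. The diene (Z)-3-(tert-butyldimethylsilyloxy)penta-1,3-diene F5 is made from 9 (t-BuMe2SiOTf, Et3N). It is combined with 4 under EtAlCl2 catalysis (toluene, −20 °C → rt), which should give the cis-fused 9-oxo Diels–Alder adduct F6 with the C10 methyl cis to the C7 side chain. LiAlH4 gives the C9 alcohol F7, and NaH, CS2 and MeI its xanthate F8. Bu3SnH–AIBN (Barton–McCombie) gives the 9-deoxy silyl enol ether F9. AcOH–THF–H2O frees the cis-fused 3-ketone F10. IBX (DMSO–toluene, 70 °C) dehydrogenates it through the C3–C4 enol, the direction of enolisation favoured by the cis ring fusion and the C4 methyl, returning to the route at 13.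

Step 11. Most likely to go wrong: no turnover at the hindered tetrasubstituted olefin because the triol ties up the iridium, or hydrogen delivered to the α face if part of the C3 carbinol has the α configuration.

Fallback (keep the ketone and hydrogenate the enone on a surface): from 15, catecholborane with RhCl(PPh3)3 (THF; then NaBO3) should hydroborate only the isopropenyl group and give the 6β,12-dihydroxy enone F11. H2 over Pd/C in EtOAc–pyridine, where the 6β-hydroxyl anchors the β face and the basic medium favours the cis ring fusion of 10-methyl-4-en-3-ones, should give the cis-fused 6β,12-dihydroxy ketone F12. PhI(OAc)2–TEMPO closes the lactone and returns to the route at 18.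

Step 17. Most likely to go wrong: slow acylation of the hindered tertiary alkoxide, and isomerisation of the angeloyl group to tiglate if the conditions have to be forced.

Fallback (build the Z olefin after the ester bond): from 22, 2-(diphenoxyphosphoryl)propanoic acid with DCC and DMAP (CH2Cl2, 40 °C) should give the phosphonopropanoate ester F13. This acyl group has nothing to isomerise, so forcing is harmless. A Z-selective Horner–Wadsworth–Emmons olefination of F13 with acetaldehyde (NaH, THF, −78 → 0 °C) then returns to the route at 25.

## Further compounds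

F1 | step 20 | (11S)-8α,11-dihydroxy-5βH-eudesma-1,3-dien-12,6β-olide | O[C@]1(C)C(=O)O[C@H]2[C@@H]3C(C)=CC=C[C@]3(C)C[C@H](O)[C@H]21
F2 | step 20 | (11S)-8α-acetoxy-11-hydroxy-5βH-eudesma-1,3-dien-12,6β-olide | O[C@]1(C)C(=O)O[C@H]2[C@@H]3C(C)=CC=C[C@]3(C)C[C@H](OC(C)=O)[C@H]21
F3 | step 20 | (1(10)Z,2Z,4E,11S)-8α-acetoxy-11-hydroxygermacra-1(10),2,4-trien-12,6β-olide | O[C@]1(C)C(=O)O[C@H]2/C=C(\C)/C=C\C=C(\C)C[C@H](OC(C)=O)[C@H]21
F4 | step 20 | (1(10)Z,4E,11S)-8α-acetoxy-11-hydroxygermacra-1(10),4-dien-12,6β-olide | O[C@]1(C)C(=O)O[C@H]2/C=C(\C)CC/C=C(/C)C[C@H](OC(C)=O)[C@H]21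
F5 | step 7 | (Z)-3-(tert-butyldimethylsilyloxy)penta-1,3-diene | C=C/C(O[Si](C)(C)C(C)(C)C)=C/C
F6 | step 7 | 3,8α-bis(tert-butyldimethylsilyloxy)-9-oxo-5βH-eudesma-2,11-diene (cis-fused Diels–Alder adduct, C4 as formed) | CC(=C)[C@@H]1[C@@H](O[Si](C)(C)C(C)(C)C)C(=O)[C@@]2(C)CC=C(O[Si](C)(C)C(C)(C)C)C(C)[C@H]2C1
F7 | step 7 | 3,8α-bis(tert-butyldimethylsilyloxy)-5βH-eudesma-2,11-dien-9-ol | CC(=C)[C@@H]1[C@@H](O[Si](C)(C)C(C)(C)C)C(O)[C@@]2(C)CC=C(O[Si](C)(C)C(C)(C)C)C(C)[C@H]2C1
F8 | step 7 | S-methyl xanthate of F7 | CC(=C)[C@@H]1[C@@H](O[Si](C)(C)C(C)(C)C)C(OC(=S)SC)[C@@]2(C)CC=C(O[Si](C)(C)C(C)(C)C)C(C)[C@H]2C1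
F9 | step 7 | 3,8α-bis(tert-butyldimethylsilyloxy)-5βH-eudesma-2,11-diene | CC(=C)[C@@H]1[C@@H](O[Si](C)(C)C(C)(C)C)C[C@@]2(C)CC=C(O[Si](C)(C)C(C)(C)C)C(C)[C@H]2C1
F10 | step 7 | 8α-(tert-butyldimethylsilyloxy)-5βH-eudesm-11-en-3-one (cis-fused) | CC(=C)[C@@H]1[C@@H](O[Si](C)(C)C(C)(C)C)C[C@@]2(C)CCC(=O)C(C)[C@H]2C1
F11 | step 11 | 6β,12-dihydroxy-8α-(tert-butyldimethylsilyloxy)eudesm-4-en-3-one, C11 epimers | OCC(C)[C@@H]1[C@@H](O[Si](C)(C)C(C)(C)C)C[C@@]2(C)CCC(=O)C(C)=C2[C@@H]1O
F12 | step 11 | 6β,12-dihydroxy-8α-(tert-butyldimethylsilyloxy)-4βH,5βH-eudesman-3-one, C11 epimers | OCC(C)[C@@H]1[C@@H](O[Si](C)(C)C(C)(C)C)C[C@@]2(C)CCC(=O)[C@@H](C)[C@H]2[C@@H]1O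
F13 | step 17 | (11S)-11-[2-(diphenoxyphosphoryl)propanoyloxy]-8α-(tert-butyldimethylsilyloxy)-5βH-eudesma-1,3-dien-12,6β-olide | CC(P(=O)(Oc1ccccc1)Oc1ccccc1)C(=O)O[C@]1(C)C(=O)O[C@H]2[C@@H]3C(C)=CC=C[C@]3(C)C[C@H](O[Si](C)(C)C(C)(C)C)[C@H]21
A1 | alternative 1 | open-chain nitro triene ester (primary nitro at C8; Z-C1=C10, E-C4=C5, E-C6=C7; C11 triethylsilyl ether) | [O-][N+](=O)CC/C(C)=C\CC/C(C)=C/C=C/[C@](C)(O[Si](CC)(CC)CC)C(=O)OC
A2 | alternative 1 | isoxazoline-fused cyclodecadiene | COC(=O)[C@@](C)(O[Si](CC)(CC)CC)[C@H]3[C@@H]2/C=C(\C)CC/C=C(/C)CC3=NO2
A3 | alternative 2 | thirteen-membered cyclic diallyl ether (O between C6 and C13; C8 and C13 trans across C7=C11) | O1C/C=C(\C)CC/C=C(/C)C[C@H](O[Si](C)(C)C(C)(C)C)/C=C(CO[Si](C)(C)C(C)(C)C)/C1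
A4 | alternative 2 | cyclodecadienol with C7 alkenyl side chain | C=C(CO[Si](C)(C)C(C)(C)C)[C@H]1[C@@H](O)/C=C(\C)CC/C=C(/C)C[C@@H]1O[Si](C)(C)C(C)(C)C
A5 | alternative 3 | cis-1,2-dialkenylcyclohexanol (C5 carbinol with isopropenyl, C10 with methyl and vinyl) | CC1(C)OC[C@@](C)(O1)[C@H]2[C@@H](OCc3ccc(OC)cc3)[C@](O)(C(C)=C)[C@](C)(C=C)C[C@@H]2O[Si](C)(C)C(C)(C)C
A6 | alternative 3 | cyclodecadienyl C5 triflate | CC1(C)OC[C@@](C)(O1)[C@H]2[C@@H](OCc3ccc(OC)cc3)/C(OS(=O)(=O)C(F)(F)F)=C(\C)CC/C=C(/C)C[C@@H]2O[Si](C)(C)C(C)(C)C
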